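Counting Z in all its forms, every Z costs one J and one G, so a flask in which G is the limiting reagent has a ceiling on its Z: the charge of G over the charge of J.

| flask | J | G | E | temperature | remark | time |
|---|---|---|---|---|---|---|
| Wednesday's | 50 mM | 45 mM | 0.22 mM | 110 °C | run made earlier |  |
| gamma | 60 mM | 60.0 mM | 0.22 mM | 110 °C |  | 3.0 h |
| eta | 45 mM | 45.0 mM | 0.15 mM | 110 °C |  | 3.0 h |
| delta | 200 mM | 45.0 mM | 0.22 mM | 110 °C |  | 3.0 h |
| zeta | 45 mM | 45.0 mM | 0.22 mM | 110 °C |  | 3.0 h |
| alpha | 150 mM | 150 mM | 0.22 mM | 90 °C |  | 3.0 h |

Wednesday's run (percent of the J charged)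

| time / min | Z / % |
|---|---|
| 8.00 | 7 |
| 12.0 | 12 |
| 20.0 | 23 |
| 30.0 | 28 |
| 50.0 | 41 |
| 80.0 | 50 |
| 120 | 59 |

(scatter of a reading: 1.5 percentage points)

- the numbers in the tables scatter with a standard deviation of 1.5 percentage points
- a reading or a percentage of Z counts all its forms, free or not
- the earlier runs do not show what temperature does; that part of a forecast is a guess
- no earlier run changes the charge of E; that part of a forecast is a guess

* the flasks by amount of Z, in percent of the J charged, highest first, at 3.0 h (gamma / eta / delta / zeta / alpha)
* the same order at 10 min (gamma / eta / delta / zeta / alpha)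
* the amount of Z, in percent of the J charged of the flask you put first, at 3.0 h
* the amount of Z, in percent of the J charged of the flask you put last, at 3.0 h

For delta, with 200 mM of J against 45.0 mM of G, this ratio of charges, the G ceiling, comes to 22.5% of the J charged.

Whether delta reaches it by 3.0 h can be read from Wednesday's run. At 20.0 min that run reads 23% of its J as Z, which is 11.5 mM of its G gone, so I read a pseudo-first-order constant for G of roughly 0.0148 min⁻¹ at a J charge of 50 mM. Taken in proportion to J, this gives G in delta a half-life of about 11.7 min, far shorter than the 3.0 h asked, so I commit to delta standing at its ceiling.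

The forecast gives gamma > zeta > alpha > eta > delta at 3.0 h and gamma > zeta > alpha > delta > eta at 10 min, with 76% for the first flask (range 64% to 82%) and 22% for the last (range 19.5% to 22.5%). Of delta it says: “G runs out, capped at 22.5% of J, about 22%”.

The flasks give alpha > gamma > zeta > eta > delta at 3.0 h and alpha > gamma > zeta > delta > eta at 10 min. Alpha comes first at 80.0%, and gamma, which the forecast put first, comes second at 76.8%. Delta comes last at 22.5%, on its G ceiling of 22.5%.

    D ⇌ Z, rate k1*(cs1 - [Z]) while solid is left; crystals form when [Z] > cs1 (solubility = 27.0 mM, k = 0.00414 s⁻¹)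
    J + G + E → E + Z (k = 23.2 L² mol⁻² s⁻¹, Ea = 42.0 kJ mol⁻¹)
    (constants at 110 °C)

In delta the half-life of G by the path from J, G and E to Z is 0.21 h at 0.202 h, far below the 3.0 h of the run, while the half-life of J by that path at 3.00 h is 230 d. At that time delta holds G at 0.0151% of its own charge and J at 77.5% of the J charged. The neighbour of delta charged with 340 mM of J has a G ceiling of 13.2% and gives 13.2% at 3.00 h.

The data stem from a simulated flask with constants of no real substance, noise included.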